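**Retrosynthetic overview**

1. The target is the achiral flavone 2-(2,5-dihydroxy-3,4-dimethoxyphenyl)-5-hydroxy-7-methoxy-4H-chromen-4-one. Its three free phenols are carried as benzyl ethers and released last; the C4 carbonyl and the C2=C3 double bond are installed late on a flavan (C4 CH2 → CHOH → C=O, then dehydrogenation).
2. Structural feature: ring C (O1, C2, C3, C4, C4a, C8a) is fused to the phloroglucinol-type ring A through C4a and C8a, and O1–C8a–C4a–C4 are the four atoms of an ortho-quinone methide. Ring C is therefore cut at O1–C2 and C3–C4 into a ring A 2-hydroxybenzyl alcohol and a ring B styrene (inverse-demand hetero-Diels–Alder).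
3. Ring A partner: 2,4,6-trimethoxybenzaldehyde, chelation-directed bis-demethylation, monobenzylation, reduction. This places the formyl carbon unambiguously between the two oxygens that become O1 and the C5 oxygen, which direct formylation of 5-methoxyresorcinol would not do.
4. Ring B partner: 2,3-dimethoxyphenol, para-quinone, hydroquinone dibenzyl ether, bromination, Suzuki vinylation.
5. Ring order: rings A and B are bought as arenes; ring C is the only ring formed (key step) and is then oxidised to the pyranone.

Key step: step 9

Remark: compounds 13 to 16 are racemic (14 also a mixture of C4 epimers); no stereocontrol is needed because C2 and C4 both end as trigonal carbons of the flavone, which has no stereocentre.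

**Route**

Step 1
Reactants: 1 2,3-dimethoxyphenol
Product: 2 2,3-dimethoxycyclohexa-2,5-diene-1,4-dione (2,3-dimethoxy-1,4-benzoquinone)
Conditions: (KO3S)2NO (Fremy's salt, 2.2 equiv), KH2PO4, H2O–acetone, 0 °C → rt
Reagents that add atoms: potassium nitrosodisulfonate, [K+].[K+].[O]N(S(=O)(=O)[O-])S(=O)(=O)[O-]
Why: Teuber oxidation, in which the nitroxyl radical converts a phenol with a free para position into the para-benzoquinone, and here the carbon para to the hydroxyl is unsubstituted.

Step 2
Reactants: 2 2,3-dimethoxy-1,4-benzoquinone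
Product: 3 2,3-dimethoxybenzene-1,4-diol
Conditions: Na2S2O4 (aq.), EtOAc, rt, N2
Reagents that add atoms: none
Why: Dithionite reduction of a quinone to its hydroquinone is a fast two-electron reduction that leaves the methyl ethers untouched.

Step 3
Reactants: 3 2,3-dimethoxybenzene-1,4-diol
Product: 4 1,4-bis(benzyloxy)-2,3-dimethoxybenzene
Conditions: BnBr (2.4 equiv), K2CO3 (3 equiv), DMF, 60 °C, N2
Reagents that add atoms: benzyl bromide, BrCc1ccccc1
Why: Williamson etherification of both phenoxides, run with exclusion of air because the hydroquinone dianion is easily reoxidised.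

Step 4
Reactants: 4 1,4-bis(benzyloxy)-2,3-dimethoxybenzene
Product: 5 1,4-bis(benzyloxy)-5-bromo-2,3-dimethoxybenzene
Conditions: NBS (1.05 equiv), MeCN, 0 °C → rt, dark
Reagents that add atoms: N-bromosuccinimide, O=C1CCC(=O)N1Br
Why: Electrophilic aromatic bromination, in which the two free ring positions are equivalent by symmetry (each ortho to a benzyloxy and para to a methoxy group) and the first bromine slows a second substitution.

Step 5
Reactants: 5 1,4-bis(benzyloxy)-5-bromo-2,3-dimethoxybenzene; 6 2-ethenyl-4,4,5,5-tetramethyl-1,3,2-dioxaborolane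
Product: 7 1-ethenyl-2,5-bis(benzyloxy)-3,4-dimethoxybenzene
Conditions: 6 (1.5 equiv), PdCl2(dppf) (5 mol%), K2CO3 (3 equiv), 1,4-dioxane–H2O, 90 °C
Reagents that add atoms: none
Why: Suzuki–Miyaura cross-coupling of an aryl bromide with a vinylboronate, to which aryl benzyl and methyl ethers are inert.

Step 6
Reactants: 8 2,4,6-trimethoxybenzaldehyde
Product: 9 2,6-dihydroxy-4-methoxybenzaldehyde
Conditions: AlCl3 (5 equiv), CH2Cl2, 0 °C → reflux; then 1 M HCl
Reagents that add atoms: none
Why: Lewis-acid ether cleavage directed by chelation, in which only the two methoxy groups ortho to the formyl group can form a six-membered aluminium chelate with the carbonyl oxygen, so the para methoxy group should survive.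

Step 7
Reactants: 9 2,6-dihydroxy-4-methoxybenzaldehyde
Product: 10 2-(benzyloxy)-6-hydroxy-4-methoxybenzaldehyde
Conditions: BnBr (1.05 equiv), K2CO3 (1.1 equiv), DMF, rt
Reagents that add atoms: benzyl bromide, BrCc1ccccc1
Why: Williamson etherification of one of two equivalent phenols, after which the remaining hydroxyl is held in a hydrogen bond to the formyl oxygen and is alkylated much more slowly.

Step 8
Reactants: 10 2-(benzyloxy)-6-hydroxy-4-methoxybenzaldehyde
Product: 11 3-(benzyloxy)-2-(hydroxymethyl)-5-methoxyphenol
Conditions: NaBH4 (1.2 equiv), THF–MeOH, −10 → 0 °C, short reaction time; pH 7 buffer work-up, cold; used at once without chromatography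
Reagents that add atoms: none
Why: Borohydride reduction of an aldehyde to the primary alcohol, kept cold, brief and neutral so that the electron-rich 2-hydroxybenzyl alcohol does not ionise before the next step.

Step 9
Reactants: 11 3-(benzyloxy)-2-(hydroxymethyl)-5-methoxyphenol; 7 1-ethenyl-2,5-bis(benzyloxy)-3,4-dimethoxybenzene
Product: 13 racemic 5-(benzyloxy)-7-methoxy-2-[2,5-bis(benzyloxy)-3,4-dimethoxyphenyl]chroman, via ortho-quinone methide 12 (not isolated)
Conditions: 7 (3 equiv), BHT (5 mol%), o-xylene, 140 °C, N2, 11 added slowly by syringe pump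
Reagents that add atoms: none
Why: Heating dehydrates 11 (loss of water across the phenol O–H and the benzylic C–OH) to ortho-quinone methide 12, an electron-poor heterodiene made of O1, C8a, C4a and the C4 methylene; only one such species can form because the other ring A oxygen ortho to the methylene is benzylated. 12 should add to the electron-rich styrene 7 in an asynchronous inverse-electron-demand hetero-Diels–Alder reaction, the known ortho-quinone methide/styrene route to flavans: the styrene CH2 bonds first to the methide carbon (C3–C4) while positive charge builds at the benzylic carbon, stabilised by the ortho benzyloxy and para methoxy groups of ring B, and the carbonyl oxygen then closes O1–C2. Ring C is thus closed as a six-membered ring in the (4+2) cycloaddition mode, driven by rearomatisation of ring A. The new stereocentre C2 arises from achiral partners with no controlling element, so 13 is racemic, which is acceptable because C2 becomes trigonal in step 12. The step needs 2-aryl regiochemistry, secured by the polarisation of both partners (nucleophilic terminal alkene carbon, electrophilic methide carbon), and it needs the cycloaddition to outrun C-alkylation of ring A by 12, for which 12 is kept at low stationary concentration by slow addition into excess 7, with a radical inhibitor against styrene polymerisation.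

Step 10
Reactants: 13 racemic 5-(benzyloxy)-7-methoxy-2-[2,5-bis(benzyloxy)-3,4-dimethoxyphenyl]chroman
Product: 14 racemic 5-(benzyloxy)-7-methoxy-2-[2,5-bis(benzyloxy)-3,4-dimethoxyphenyl]chroman-4-ol (mixture of C4 epimers)
Conditions: DDQ (1.2 equiv), CH2Cl2–pH 7 phosphate buffer, 0 °C → rt, dark
Reagents that add atoms: water, O
Why: DDQ benzylic oxidation by hydride abstraction at C4, whose cation is stabilised by O1 and the 5-benzyloxy group (both ortho) and the 7-methoxy group (para) and is captured by water; the new C4 stereocentre needs no control because it is oxidised in the next step.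

Step 11
Reactants: 14 racemic 5-(benzyloxy)-7-methoxy-2-[2,5-bis(benzyloxy)-3,4-dimethoxyphenyl]chroman-4-ol
Product: 15 racemic 5-(benzyloxy)-7-methoxy-2-[2,5-bis(benzyloxy)-3,4-dimethoxyphenyl]chroman-4-one
Conditions: Dess–Martin periodinane (1.3 equiv), NaHCO3, CH2Cl2, 0 °C → rt
Reagents that add atoms: none
Why: Dess–Martin oxidation of a secondary benzylic alcohol to the aryl ketone under buffered conditions that should not ionise the acid-labile C4 hydroxyl and that leave benzyl ethers untouched.

Step 12
Reactants: 15 racemic 5-(benzyloxy)-7-methoxy-2-[2,5-bis(benzyloxy)-3,4-dimethoxyphenyl]chroman-4-one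
Product: 17 5-(benzyloxy)-2-[2,5-bis(benzyloxy)-3,4-dimethoxyphenyl]-7-methoxy-4H-chromen-4-one, via 3-iodoflavanone 16 (not isolated)
Conditions: I2 (10 mol%), DMSO, 120 °C
Reagents that add atoms: none
Why: Iodine/DMSO dehydrogenation of a flavanone, in which the enol is iodinated at C3, hydrogen iodide is eliminated to give the C2=C3 double bond, and DMSO reoxidises the hydrogen iodide to iodine; the C2 stereocentre is erased here.

Step 13
Reactants: 17 5-(benzyloxy)-2-[2,5-bis(benzyloxy)-3,4-dimethoxyphenyl]-7-methoxy-4H-chromen-4-one
Product: 18 2-(2,5-dihydroxy-3,4-dimethoxyphenyl)-5-hydroxy-7-methoxy-4H-chromen-4-one (target)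
Conditions: H2 (1 atm), 10% Pd/C, EtOAc–MeOH, rt; filtered and concentrated under N2
Reagents that add atoms: none
Why: Catalytic hydrogenolysis of three aryl benzyl ethers, in which the chromone double bond (a vinylogous ester) is reduced far more slowly and the methyl ethers are inert; the hydroquinone-type ring B is kept from air during isolation.

**Compound list**

1 | 2,3-dimethoxyphenol | COc1cccc(O)c1OC | starting material
2 | 2,3-dimethoxycyclohexa-2,5-diene-1,4-dione | COC1=C(OC)C(=O)C=CC1=O | intermediate
3 | 2,3-dimethoxybenzene-1,4-diol | COc1c(O)ccc(O)c1OC | intermediate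
4 | 1,4-bis(benzyloxy)-2,3-dimethoxybenzene | COc1c(OCc2ccccc2)ccc(OCc2ccccc2)c1OC | intermediate
5 | 1,4-bis(benzyloxy)-5-bromo-2,3-dimethoxybenzene | COc1c(OCc2ccccc2)cc(Br)c(OCc2ccccc2)c1OC | intermediate
6 | 2-ethenyl-4,4,5,5-tetramethyl-1,3,2-dioxaborolane | C=CB1OC(C)(C)C(C)(C)O1 | starting material
7 | 1-ethenyl-2,5-bis(benzyloxy)-3,4-dimethoxybenzene | C=Cc1cc(OCc2ccccc2)c(OC)c(OC)c1OCc1ccccc1 | intermediate
8 | 2,4,6-trimethoxybenzaldehyde | COc1cc(OC)c(C=O)c(OC)c1 | starting material
9 | 2,6-dihydroxy-4-methoxybenzaldehyde | COc1cc(O)c(C=O)c(O)c1 | intermediate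
10 | 2-(benzyloxy)-6-hydroxy-4-methoxybenzaldehyde | COc1cc(O)c(C=O)c(OCc2ccccc2)c1 | intermediate
11 | 3-(benzyloxy)-2-(hydroxymethyl)-5-methoxyphenol | COc1cc(O)c(CO)c(OCc2ccccc2)c1 | intermediate
12 | 5-(benzyloxy)-3-methoxy-6-methylidenecyclohexa-2,4-dien-1-one (ortho-quinone methide, not isolated) | C=C1C(=O)C=C(OC)C=C1OCc1ccccc1 | intermediate
13 | racemic 5-(benzyloxy)-7-methoxy-2-[2,5-bis(benzyloxy)-3,4-dimethoxyphenyl]chroman | COc1cc(OCc2ccccc2)c2c(c1)OC(c1cc(OCc3ccccc3)c(OC)c(OC)c1OCc1ccccc1)CC2 | intermediate
14 | racemic 5-(benzyloxy)-7-methoxy-2-[2,5-bis(benzyloxy)-3,4-dimethoxyphenyl]chroman-4-ol, mixture of C4 epimers | COc1cc(OCc2ccccc2)c2c(c1)OC(c1cc(OCc3ccccc3)c(OC)c(OC)c1OCc1ccccc1)CC2O | intermediate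
15 | racemic 5-(benzyloxy)-7-methoxy-2-[2,5-bis(benzyloxy)-3,4-dimethoxyphenyl]chroman-4-one | COc1cc(OCc2ccccc2)c2c(c1)OC(c1cc(OCc3ccccc3)c(OC)c(OC)c1OCc1ccccc1)CC2=O | intermediate
16 | racemic 5-(benzyloxy)-2-[2,5-bis(benzyloxy)-3,4-dimethoxyphenyl]-3-iodo-7-methoxychroman-4-one (relative configuration not fixed, not isolated) | COc1cc(OCc2ccccc2)c2c(c1)OC(c1cc(OCc3ccccc3)c(OC)c(OC)c1OCc1ccccc1)C(I)C2=O | intermediate
17 | 5-(benzyloxy)-2-[2,5-bis(benzyloxy)-3,4-dimethoxyphenyl]-7-methoxy-4H-chromen-4-one | COc1cc(OCc2ccccc2)c2c(=O)cc(-c3cc(OCc4ccccc4)c(OC)c(OC)c3OCc3ccccc3)oc2c1 | intermediate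
18 | 2-(2,5-dihydroxy-3,4-dimethoxyphenyl)-5-hydroxy-7-methoxy-4H-chromen-4-one | COc1cc(O)c2c(=O)cc(-c3cc(O)c(OC)c(OC)c3O)oc2c1 | target

**Step count and risks**

Total step count: 13. Longest linear sequence: 10 steps (steps 1 to 5, then 9 to 13); the ring A branch (steps 6 to 8) joins at step 9.

Steps most likely to fail:

Step 9 (key cycloaddition). The quinone methide may be consumed faster by C-alkylation of the nucleophilic ring A positions of unreacted 11 or of product 13, or by self-oligomerisation, than by cycloaddition, and the styrene may polymerise at the temperature needed. The fallback gives up the cycloaddition and builds ring C by aldol condensation and oxidative oxa-Michael closure. It sets out from bromide 5: bromine–lithium exchange (n-BuLi, THF, −78 °C) and quenching with DMF should give 2,5-bis(benzyloxy)-3,4-dimethoxybenzaldehyde F1. Purchased 1-(2,6-dihydroxy-4-methoxyphenyl)ethanone F2 is monobenzylated under the conditions of step 7 to 1-[2-(benzyloxy)-6-hydroxy-4-methoxyphenyl]ethanone F3. Claisen–Schmidt condensation of F3 with F1 (KOH, EtOH, rt) should give (E)-1-[2-(benzyloxy)-6-hydroxy-4-methoxyphenyl]-3-[2,5-bis(benzyloxy)-3,4-dimethoxyphenyl]prop-2-en-1-one F4. Oxidative cyclisation of this 2'-hydroxychalcone with I2 (cat.) in DMSO at 120 °C should give the protected flavone directly, so the fallback comes back to the route at 17 and steps 10 to 12 fall away.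

Step 10 (DDQ oxidation at C4). Hydride abstraction may occur at C2 instead of C4, because C2 is flanked by O1 and the very electron-rich ring B, which would open the ring to a dihydrochalcone. The C4 cation may also lose a proton to a flav-3-ene and be oxidised on to a flavylium salt, and benzyl ethers may be cleaved oxidatively. The fallback carries the C4 oxygen into the cycloaddition instead of adding it afterwards. It sets out from aldehyde 10 and styrene 7: with trimethyl orthoformate and an acid catalyst (camphorsulfonic acid or Sc(OTf)3, CH2Cl2, rt) the aldehyde should form the acetal 3-(benzyloxy)-2-(dimethoxymethyl)-5-methoxyphenol F5. This loses methanol to the alkoxy-substituted quinone methide 5-(benzyloxy)-3-methoxy-6-(methoxymethylidene)cyclohexa-2,4-dien-1-one F6, which should add to 7 in the same hetero-Diels–Alder sense to give racemic 5-(benzyloxy)-4,7-dimethoxy-2-[2,5-bis(benzyloxy)-3,4-dimethoxyphenyl]chroman F7. Mild aqueous acid (dilute HCl, THF–H2O) exchanges the benzylic methoxy group for hydroxyl, and the fallback comes back to the route at 14.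

Step 8 (reduction to the benzyl alcohol). The product may ionise to the quinone methide during reduction or work-up, giving over-reduction to the methylphenol by hydride capture or oligomers on concentration. The fallback replaces the alcohol by a stable amine precursor of the same quinone methide. It sets out from aldehyde 10: reductive amination with dimethylamine (NaBH(OAc)3, 1,2-dichloroethane, rt) should give the Mannich base 3-(benzyloxy)-2-[(dimethylamino)methyl]-5-methoxyphenol F8, which can be stored. Heating F8 with excess 7 in o-xylene should expel dimethylamine to give 12 and then the cycloadduct, so the fallback comes back to the route at 13.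

**Further compounds**

F1 | step 9 | 2,5-bis(benzyloxy)-3,4-dimethoxybenzaldehyde | O=Cc1cc(OCc2ccccc2)c(OC)c(OC)c1OCc1ccccc1
F2 | step 9 | 1-(2,6-dihydroxy-4-methoxyphenyl)ethanone (purchased) | COc1cc(O)c(C(C)=O)c(O)c1
F3 | step 9 | 1-[2-(benzyloxy)-6-hydroxy-4-methoxyphenyl]ethanone | COc1cc(O)c(C(C)=O)c(OCc2ccccc2)c1
F4 | step 9 | (E)-1-[2-(benzyloxy)-6-hydroxy-4-methoxyphenyl]-3-[2,5-bis(benzyloxy)-3,4-dimethoxyphenyl]prop-2-en-1-one | COc1cc(O)c(C(=O)/C=C/c2cc(OCc3ccccc3)c(OC)c(OC)c2OCc2ccccc2)c(OCc2ccccc2)c1
F5 | step 10 | 3-(benzyloxy)-2-(dimethoxymethyl)-5-methoxyphenol | COc1cc(O)c(C(OC)OC)c(OCc2ccccc2)c1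
F6 | step 10 | 5-(benzyloxy)-3-methoxy-6-(methoxymethylidene)cyclohexa-2,4-dien-1-one (alkene geometry not fixed, not isolated) | COC=C1C(=O)C=C(OC)C=C1OCc1ccccc1
F7 | step 10 | racemic 5-(benzyloxy)-4,7-dimethoxy-2-[2,5-bis(benzyloxy)-3,4-dimethoxyphenyl]chroman (mixture of C4 epimers) | COc1cc(OCc2ccccc2)c2c(c1)OC(c1cc(OCc3ccccc3)c(OC)c(OC)c1OCc1ccccc1)CC2OC
F8 | step 8 | 3-(benzyloxy)-2-[(dimethylamino)methyl]-5-methoxyphenol | COc1cc(O)c(CN(C)C)c(OCc2ccccc2)c1
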